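## Analysis of the target

The target is a symmetric dimer: two identical 7-acetyl-3,6,8-trihydroxy-4,4-dimethylnaphthalen-1(4H)-one units joined by one methylene carbon between C2 and C2'. In each half, ring A is a benzene ring substituted at five carbons (C4a, C6-OH, C7-acetyl, C8-OH, C8a) with a single hydrogen at C5. Ring B is a non-aromatic six-membered ring made of the C1 ketone, the enolised C2=C3(OH) unit and the quaternary C4 with two methyl groups, which keeps ring B from aromatising. There is no stereocentre, so the problems are regiochemical and chemoselective. The sensitive parts are the enolised cyclic 1,3-diones (acidic, nucleophilic at C2 and at oxygen), the methylene-bis(1,3-dione) bridge (retro-Michael cleavage, acid-induced cyclodehydration to a pyran) and the chelated, oxidation-prone polyphenol. The hard points are the quaternary benzylic carbon next to an oxygenated carbon, the placing of an acetyl group between two ring A oxygens that must first be told apart, and bridging at C2 without touching C5 or oxygen. The strategy rests on ring B: the two-carbon unit C2=C3(O) sits between the C1 carbonyl on C8a and the quaternary C4 on C4a. Taking it out leaves a 2,2-dimethylbenzocyclobutenone, whose acyl–CMe2 bond can be opened to a vinylketene and closed again around an oxygenated alkyne.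

## Retrosynthetic reasoning

**15 to two molecules of 12 plus 13.** Both C2–CH2 bonds are cut. The bridge is the most fragile element of 15, so it is made last, under nearly neutral conditions, after all Lewis acid chemistry. The forward reaction needs 13 to react at C2 of 12, the carbon of a vinylogous acid, and not at the hindered, doubly acyl-deactivated C5 or at oxygen.

**12 to 11.** Two O–alkyl bonds are cut, C6–O–methyl and C3–O–ethyl. The C3 oxygen stays an ethyl enol ether from the annulation through all ring A chemistry, because this masks C2, which as a free 1,3-dione carbon would itself be acylated. Both alkyl groups then fall in one operation.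

**11 to 10 to 9 to 8.** The C7–acetyl bond is cut. C7 lies between two oxygens and resists intermolecular acylation, but an acetyl group released from the C8 oxygen has C7 as its only free ortho position. The para position C5 is screened by the C6 methoxy group and the peri gem-dimethyl group. This needs the C8 oxygen to be distinguished from the C6 oxygen. In 8 only the C8 methoxy group is peri to the C1 carbonyl, so chelation-controlled demethylation can free it alone.

**8 to 5 plus 6.** C1–C2 and C3–C4 are cut. Removing the oxygenated two-carbon unit leaves C8a with an acyl carbon and C4a with the CMe2 carbon, joined in 5 as a four-membered ring. The quaternary carbon therefore arrives intact and is not made by alkylation next to the arene. The ring-opened form 7 has the polarity that matches 6. The forward reaction must open the acyl–CMe2 bond at a temperature that 6 survives, and join C1–C2 and C3–C4 in this orientation.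

**5 to 4 to 1 plus 2, through 3.** The two aryl–carbon bonds of the four-membered ring are cut, which is a [2+2] cycloaddition of aryne 3 with ketene silyl acetal 2. Because 1 is symmetric, either hydrogen next to bromine leads to the same aryne. The methoxy group beside the aryne bond steers the ketal carbon to its side, so the later C1 carbonyl ends up peri to the C8 oxygen.

## Alternatives that were turned down

**Alternative 1: aldol aromatisation of a bridged bis(acyl-trione).**
- Disconnection: the C4a–C5 bond of each ring A is cut, unravelling ring A into an acetoacetyl side chain on a pre-formed, methylene-bridged pair of 4,4-dimethylcyclohexanetrione rings, A2.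
- Forward key step: a double intramolecular aldol condensation. The terminal methyl carbon of each side chain attacks the ring carbonyl next to CMe2, and dehydration aromatises both rings A to give A1.
- For: it follows polyketide logic, builds both aromatic rings at once on a symmetric substrate, uses cheap phloroglucinol-type chemistry, and needs neither an aryne nor light.
- Against:
  - The nucleophile is the least acidic carbon of a polycarbonyl array, and the electrophile is a carbonyl of an enolised triketone that is anionic under base.
  - The enol oxygen at that position can close onto the side-chain ketone to a fused 2-methyl-4-pyranone ring, the usual fate of such systems.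
  - The bridge of A2 is exposed to strong base or acid and can exchange by retro-Michael reaction.
  - A1 lacks both C7 acetyl groups, which would have to be introduced twice on a dimer with four free phenols and the bridge in place.
- Comparison: Alternative 1 is stronger in convergence and material cost. The chosen route instead makes each skeletal bond with defined regiochemistry, acetylates a monomer with differentiated oxygens, and forms the bridge last. With the synthesis of A2 and the acetylations counted, Alternative 1 is not shorter.

**Alternative 2: dearomative gem-dimethylation.**
- Disconnection: both C4–CH3 bonds are cut, leading back to the fully aromatic naphthalenediol ester A4.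
- Forward key step: the dianion of A4 is C-methylated twice at C4 with a methyl electrophile, giving A3 with the quaternary carbon and a dearomatised ring B.
- For: A4 comes from classical condensation chemistry, the reagents are cheap, the C2 ester blocks C2 and is lost later by decarboxylation, and the procedure scales without special equipment. On simplicity and scale, and probably on step count to the ring B stage, it is as strong as or stronger than the chosen route.
- Against:
  - The naphtholate is ambident, so O-methylation competes.
  - The second methylation must hit a carbon that already carries a methyl group, against the peri hydrogen and with loss of aromaticity, so mixtures of mono-, di- and O-methylated material are likely.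
  - In A3 the tricarbonyl carbon C2 is still acidic and can take a third methyl group.
  - The ester has to be removed afterwards, and the ring A acetylation remains as in the chosen route.
- Comparison: the chosen strategy brings both methyl groups in already attached to C4 (from 2), so no C/O or mono/di selectivity arises, and it delivers the dione already protected as 8.

**Alternative 3: pyranone-masked polyketide cascade.**
- Disconnection: C4a–C8a and C7–C8 are cut, so both rings come from the open-chain triketo ester A6 with a tethered 6-methylpyran-4-one.
- Forward key step: the carbanion between ketone and ester adds to the pyranone carbon that carries CMe2, the pyranone opens to a 1,3-diketone, and its central carbon acylates the ester to give A5, which is identical with 12.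
- For: on paper it is the most step-economic plan. It gives the complete monomer, with the C7 acetyl group and all free hydroxyls, without protecting groups.
- Against:
  - A6 has three acidic methylene groups, and the required carbanion competes with the more acidic one between two ketones.
  - The attack is on a pyranone carbon next to a quaternary centre.
  - 3,5-Dioxo esters readily lactonise to 4-hydroxypyran-2-one rings.
  - Making A6 needs polyanion acylations.
- Comparison: if it worked, Alternative 3 would be several steps shorter, and that is conceded. The chosen route offers in its place a ring-forming step whose regiochemistry follows from polarity and aromatisation, and stable, protected intermediates.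

Key step: step 3

Remark: 15 is handled as the bis-enol tautomer drawn; 13 is used as its 37% aqueous solution and 6 as its commercial solution in hexanes. The only stereogenic carbon on the route (the ketal carbon of 4) is formed as a racemate and removed in step 2.

## Route

Step 1
Reactants: 1 1-bromo-3,5-dimethoxybenzene; 2 1-methoxy-2-methyl-1-(trimethylsiloxy)propene
Product: 4 3,5,7-trimethoxy-8,8-dimethyl-7-(trimethylsiloxy)bicyclo[4.2.0]octa-1,3,5-triene (racemic), via 3,5-dimethoxybenzyne 3 (not isolated)
Conditions: LiTMP (from TMPH, n-BuLi), 2 (2.5 equiv), THF, −78 °C to 0 °C
Reagents that add atoms: none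
Why: LiTMP removes a hydrogen between bromine and methoxy, loss of LiBr gives aryne 3, and any lithiation between the two methoxy groups is unproductive but reversible. The nucleophilic CMe2 carbon of 2 attacks the aryne carbon remote from the adjacent methoxy group, so the aryl anion develops next to oxygen and closes onto the oxocarbenium carbon (stepwise aryne–ketene silyl acetal [2+2] cycloaddition), which places the ketal carbon ortho to a methoxy group.

Step 2
Reactants: 4 3,5,7-trimethoxy-8,8-dimethyl-7-(trimethylsiloxy)bicyclo[4.2.0]octa-1,3,5-triene
Product: 5 3,5-dimethoxy-8,8-dimethylbicyclo[4.2.0]octa-1,3,5-trien-7-one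
Conditions: 48% aq. HF, MeCN, 0 °C to 20 °C
Reagents that add atoms: none
Why: Hydrolysis of a mixed silyl methyl ketal: the O–Si bond is cleaved and the hemiketal loses methanol; the benzocyclobutenone is stable to these conditions.

Step 3
Reactants: 5 3,5-dimethoxy-8,8-dimethylbicyclo[4.2.0]octa-1,3,5-trien-7-one; 6 ethoxyacetylene
Product: 8 3-ethoxy-6,8-dimethoxy-4,4-dimethylnaphthalen-1(4H)-one, via ortho-quinoid vinylketene 7 (not isolated)
Conditions: hν (Pyrex, λ > 300 nm), 6 (10 equiv), degassed benzene, 20 °C
Reagents that add atoms: none
Why: Excitation of the aryl ketone of 5 opens the four-membered ring electrocyclically (four electrons) at the acyl–CMe2 bond and gives the ortho-quinoid vinylketene 7 at ambient temperature; a thermal opening of a benzo-fused cyclobutenone is expected to need temperatures well above 100 °C, where 6 fragments by a retro-ene reaction to ketene and ethylene, so heat is not used. The nucleophilic CH terminus of 6 adds to the electrophilic ketene carbon (C1–C2), and the zwitterion, whose negative charge sits on the CMe2 carbon once the benzene ring is restored, collapses onto the ethoxy-stabilised vinyl cation (C3–C4). The closest known reaction type is the vinylketene–ynol ether annulation of cyclobutenones (Danheiser benzannulation), which is also run with photochemical ring opening, together with the [4+2] trapping of benzocyclobutenone-derived quinoid ketenes. Ring B is closed by this intermolecular [4+2] annulation, the second bond forming in a six-membered, aromatisation-driven closure. No stereocentre is formed. The step needs regioselectivity, which the opposite polarisation of ketene carbon and ynol ether secures, and it needs trapping to outrun the [1,5]-hydrogen shift from the inward methyl group to the ketene carbon, for which 6 is used in large excess at high concentration. Because C4 is quaternary, 8 cannot tautomerise to a naphthol and stays at the oxidation level of the target.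

Step 4
Reactants: 8 3-ethoxy-6,8-dimethoxy-4,4-dimethylnaphthalen-1(4H)-one
Product: 9 3-ethoxy-8-hydroxy-6-methoxy-4,4-dimethylnaphthalen-1(4H)-one
Conditions: BCl3 (1.2 equiv), CH2Cl2, −78 °C to 0 °C; then H2O
Reagents that add atoms: none
Why: Chelation-controlled demethylation: boron bridges the C1 carbonyl oxygen and the peri C8 methoxy oxygen in a six-membered chelate and chloride removes only that methyl group. The C6 methyl ether has no such assistance, and the ethyl enol ether is dealkylated more slowly at low temperature with about one equivalent.

Step 5
Reactants: 9 3-ethoxy-8-hydroxy-6-methoxy-4,4-dimethylnaphthalen-1(4H)-one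
Product: 10 6-ethoxy-3-methoxy-5,5-dimethyl-8-oxo-5,8-dihydronaphthalen-1-yl acetate
Conditions: Ac2O, Et3N, DMAP (cat.), CH2Cl2, 20 °C
Reagents that add atoms: acetic anhydride, CC(=O)OC(C)=O
Why: DMAP-catalysed O-acetylation of the hydrogen-bonded phenol; no other acylable site is free, since C2 and the C3 oxygen are tied up in the vinylogous ester.

Step 6
Reactants: 10 6-ethoxy-3-methoxy-5,5-dimethyl-8-oxo-5,8-dihydronaphthalen-1-yl acetate
Product: 11 7-acetyl-3-ethoxy-8-hydroxy-6-methoxy-4,4-dimethylnaphthalen-1(4H)-one
Conditions: TiCl4 (2.5 equiv), ClCH2CH2Cl, 0 °C to 70 °C; then aq. HCl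
Reagents that add atoms: none
Why: Fries rearrangement: the acyl group released from the C8 oxygen recombines at C7, the only free ortho position, which is also ortho to the C6 methoxy group and para to the C4a alkyl carbon. The para position C5 is screened by the C6 methoxy group and the peri gem-dimethyl group, and chelation of the product phenoxide–ketone to titanium drives the reaction.

Step 7
Reactants: 11 7-acetyl-3-ethoxy-8-hydroxy-6-methoxy-4,4-dimethylnaphthalen-1(4H)-one
Product: 12 7-acetyl-3,6,8-trihydroxy-4,4-dimethylnaphthalen-1(4H)-one
Conditions: BBr3 (5 equiv), CH2Cl2, −78 °C to 20 °C; then H2O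
Reagents that add atoms: none
Why: BBr3 cleaves the C6 methyl ether (assisted by the neighbouring acetyl carbonyl) and dealkylates the vinylogous ethyl ester by bromide attack at the ethyl group, so the enolised 1,3-dione appears on aqueous work-up; the ketones and the quaternary carbon are inert.

Step 8
Reactants: 12 7-acetyl-3,6,8-trihydroxy-4,4-dimethylnaphthalen-1(4H)-one (2 equiv); 13 formaldehyde
Product: 15 2,2'-methylenebis[7-acetyl-3,6,8-trihydroxy-4,4-dimethylnaphthalen-1(4H)-one] (CNP0295164.0), via 2-methylidene trione 14 (not isolated)
Conditions: 37% aq. CH2O (0.5 equiv), NaOAc (cat.), EtOH–H2O, 20 °C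
Reagents that add atoms: none
Why: Tandem Knoevenagel condensation and Michael addition: C2 of the 1,3-dione condenses with formaldehyde to the acceptor 14, which a second molecule of 12 attacks through C2, the reaction type by which 4-hydroxycoumarin and cyclic 1,3-diones give methylene-bis adducts. C2 is far more nucleophilic than the hindered, doubly acyl-deactivated C5, and half an equivalent of formaldehyde limits over-reaction.

## Compound list

1 | 1-bromo-3,5-dimethoxybenzene | COc1cc(Br)cc(OC)c1 | starting material
2 | 1-methoxy-2-methyl-1-(trimethylsiloxy)propene | COC(O[Si](C)(C)C)=C(C)C | starting material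
3 | 3,5-dimethoxybenzyne (1,2-didehydro-3,5-dimethoxybenzene) | COC1=CC(OC)=CC#C1 | intermediate
4 | 3,5,7-trimethoxy-8,8-dimethyl-7-(trimethylsiloxy)bicyclo[4.2.0]octa-1,3,5-triene (racemic) | COc1cc(OC)c2c(c1)C(C)(C)C2(OC)O[Si](C)(C)C | intermediate
5 | 3,5-dimethoxy-8,8-dimethylbicyclo[4.2.0]octa-1,3,5-trien-7-one | COc1cc(OC)c2c(c1)C(C)(C)C2=O | intermediate
6 | ethoxyacetylene | CCOC#C | starting material
7 | [2,4-dimethoxy-6-(propan-2-ylidene)cyclohexa-2,4-dien-1-ylidene]methanone (ortho-quinoid vinylketene) | O=C=C1C(OC)=CC(OC)=CC1=C(C)C | intermediate
8 | 3-ethoxy-6,8-dimethoxy-4,4-dimethylnaphthalen-1(4H)-one | CCOC1=CC(=O)c2c(OC)cc(OC)cc2C1(C)C | intermediate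
9 | 3-ethoxy-8-hydroxy-6-methoxy-4,4-dimethylnaphthalen-1(4H)-one | CCOC1=CC(=O)c2c(O)cc(OC)cc2C1(C)C | intermediate
10 | 6-ethoxy-3-methoxy-5,5-dimethyl-8-oxo-5,8-dihydronaphthalen-1-yl acetate | CCOC1=CC(=O)c2c(OC(C)=O)cc(OC)cc2C1(C)C | intermediate
11 | 7-acetyl-3-ethoxy-8-hydroxy-6-methoxy-4,4-dimethylnaphthalen-1(4H)-one | CCOC1=CC(=O)c2c(O)c(C(C)=O)c(OC)cc2C1(C)C | intermediate
12 | 7-acetyl-3,6,8-trihydroxy-4,4-dimethylnaphthalen-1(4H)-one | CC(=O)c1c(O)cc2c(c1O)C(=O)C=C(O)C2(C)C | intermediate
13 | formaldehyde | C=O | starting material
14 | 7-acetyl-6,8-dihydroxy-4,4-dimethyl-2-methylidenenaphthalene-1,3(2H,4H)-dione | CC(=O)c1c(O)cc2c(c1O)C(=O)C(=C)C(=O)C2(C)C | intermediate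
15 | 2,2'-methylenebis[7-acetyl-3,6,8-trihydroxy-4,4-dimethylnaphthalen-1(4H)-one] | CC(=O)c1c(O)cc2c(c1O)C(=O)C(CC1=C(O)C(C)(C)c3cc(O)c(C(C)=O)c(O)c3C1=O)=C(O)C2(C)C | target

## Step count and least certain steps

Total step count: 8. Longest linear sequence: 8 steps (1 to 15).

**Step 3 (key step).** Three processes can erode it. The first is isomerisation of 7 by a [1,5]-hydrogen shift from the inward methyl group to the ketene carbon, which at ambient temperature drains the intermediate irreversibly. The second is secondary photoreaction of the product enone with excess 6 (photocycloaddition), or photodecarbonylation of 5. The third is closure in the [2+2], ring-opening and six-electron sense, which would put the ethoxy group at C1 and remove the peri carbonyl needed in step 4. Fallback, from 1 and 2, returning at 8: palladium-catalysed α-arylation of 2 with 1 (Pd(dba)2, P(t-Bu)3, ZnF2, DMF, 80 °C) should give methyl 2-(3,5-dimethoxyphenyl)-2-methylpropanoate F1. Crossed Claisen condensation with the lithium enolate of ethyl acetate (LDA, EtOAc, THF, −78 °C to 0 °C) should give ethyl 4-(3,5-dimethoxyphenyl)-4-methyl-3-oxopentanoate F2. Intramolecular Friedel–Crafts acylation at either of the two equivalent ring positions ortho to the side chain (Eaton's reagent, P2O5 in MeSO3H, 20–40 °C) should give 3-hydroxy-6,8-dimethoxy-4,4-dimethylnaphthalen-1(4H)-one F3. Acid-catalysed enol etherification (EtOH, TsOH, toluene, reflux with removal of water) should then give 8. This closes ring B at C1–C8a and gives up the cycloaddition.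

**Step 6.** The enol ether may be dealkylated by the chlorotitanium species and an acyl group then transferred to C2. The acetate may also be lost without migration, or C7 may react sluggishly in the carbonyl-bearing ring. Fallback, from 9, returning at 11: iodination ortho to the phenol (BnMe3N ICl2, NaHCO3, CH2Cl2–MeOH, 20 °C) should give 3-ethoxy-8-hydroxy-7-iodo-6-methoxy-4,4-dimethylnaphthalen-1(4H)-one F4. Stille coupling with tributyl(1-ethoxyvinyl)stannane (Pd(PPh3)4, zerovalent palladium, CuI, toluene, 100 °C) should give 3-ethoxy-7-(1-ethoxyvinyl)-8-hydroxy-6-methoxy-4,4-dimethylnaphthalen-1(4H)-one F5. Brief treatment with 1 M HCl in THF at 0 °C should hydrolyse the aryl-bound enol ether, which reacts much faster than the vinylogous ester, to 11.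

**Step 1.** Lithiation between the two methoxy groups may stall the aryne formation. The amide or the amine may add to the aryne, or the fully substituted ketene acetal may capture the aryne too slowly, so that the aryne oligomerises. Fallback, from 1, returning at 5: palladium-catalysed α-arylation of isobutyraldehyde with 1 (Pd(OAc)2, rac-BINAP, Cs2CO3, dioxane, 80 °C) should give 2-(3,5-dimethoxyphenyl)-2-methylpropanal F6. Bromination ortho to the side chain and para to a methoxy group (NBS, MeCN, 0 °C) should give 2-(2-bromo-3,5-dimethoxyphenyl)-2-methylpropanal F7. Palladium-catalysed intramolecular acylation of the aryl bromide by the aldehyde C–H bond (Pd(OAc)2, rac-BINAP, Cs2CO3, dioxane, 110 °C) should close the four-membered ring to 5.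

**Step 4.** The protecting enol ether may be lost at the same time, or the discrimination between the two methyl ethers may be incomplete. Fallback, from 8, returning at 9: deliberate double cleavage with excess BCl3 (3 equiv, CH2Cl2, 0 °C) should give 3,8-dihydroxy-6-methoxy-4,4-dimethylnaphthalen-1(4H)-one F8. Re-etherification of the enol alone (EtOH, TsOH, toluene, reflux with removal of water) should give 9, since the phenol is not etherified under these conditions and the chelated C1 carbonyl stays a ketone.

**Step 8.** Formaldehyde may react further to oligomers, may attack C5 or bridge through oxygen, and the polyphenol may oxidise in air. Fallback, from 12, returning at 15: Mannich reaction of 12 with Eschenmoser's salt (dimethylmethyleneiminium iodide, MeCN, 0 °C) should give 7-acetyl-2-[(dimethylamino)methyl]-3,6,8-trihydroxy-4,4-dimethylnaphthalen-1(4H)-one F9. Heating F9 with one further equivalent of 12 (dioxane, 80 °C) should eliminate dimethylamine to 14, with no free formaldehyde present, and Michael addition of 12 then gives 15.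

## Further compounds

F1 | step 3 | methyl 2-(3,5-dimethoxyphenyl)-2-methylpropanoate | COC(=O)C(C)(C)c1cc(OC)cc(OC)c1
F2 | step 3 | ethyl 4-(3,5-dimethoxyphenyl)-4-methyl-3-oxopentanoate | CCOC(=O)CC(=O)C(C)(C)c1cc(OC)cc(OC)c1
F3 | step 3 | 3-hydroxy-6,8-dimethoxy-4,4-dimethylnaphthalen-1(4H)-one | COc1cc(OC)c2c(c1)C(C)(C)C(O)=CC2=O
F4 | step 6 | 3-ethoxy-8-hydroxy-7-iodo-6-methoxy-4,4-dimethylnaphthalen-1(4H)-one | CCOC1=CC(=O)c2c(O)c(I)c(OC)cc2C1(C)C
F5 | step 6 | 3-ethoxy-7-(1-ethoxyvinyl)-8-hydroxy-6-methoxy-4,4-dimethylnaphthalen-1(4H)-one | CCOC(=C)c1c(OC)cc2c(c1O)C(=O)C=C(OCC)C2(C)C
F6 | step 1 | 2-(3,5-dimethoxyphenyl)-2-methylpropanal | CC(C)(C=O)c1cc(OC)cc(OC)c1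
F7 | step 1 | 2-(2-bromo-3,5-dimethoxyphenyl)-2-methylpropanal | CC(C)(C=O)c1cc(OC)cc(OC)c1Br
F8 | step 4 | 3,8-dihydroxy-6-methoxy-4,4-dimethylnaphthalen-1(4H)-one | COc1cc(O)c2c(c1)C(C)(C)C(O)=CC2=O
F9 | step 8 | 7-acetyl-2-[(dimethylamino)methyl]-3,6,8-trihydroxy-4,4-dimethylnaphthalen-1(4H)-one | CN(C)CC1=C(O)C(C)(C)c2cc(O)c(C(C)=O)c(O)c2C1=O
A1 | alternative 1 | 2,2'-methylenebis(3,6,8-trihydroxy-4,4-dimethylnaphthalen-1(4H)-one) | Oc1cc(O)c2c(c1)C(C)(C)C(O)=C(CC1=C(O)C(C)(C)c3cc(O)cc(O)c3C1=O)C2=O
A2 | alternative 1 | 6,6'-methylenebis[3,5-dihydroxy-4,4-dimethyl-2-(3-oxobutanoyl)cyclohexa-2,5-dien-1-one] | CC(=O)CC(=O)C1=C(O)C(C)(C)C(O)=C(CC2=C(O)C(C)(C)C(O)=C(C(=O)CC(C)=O)C2=O)C1=O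
A3 | alternative 2 | methyl 3-hydroxy-6,8-dimethoxy-4,4-dimethyl-1-oxo-1,4-dihydronaphthalene-2-carboxylate | COC(=O)C1=C(O)C(C)(C)c2cc(OC)cc(OC)c2C1=O
A4 | alternative 2 | methyl 1,3-dihydroxy-6,8-dimethoxynaphthalene-2-carboxylate | COC(=O)c1c(O)cc2cc(OC)cc(OC)c2c1O
A5 | alternative 3 | 7-acetyl-3,6,8-trihydroxy-4,4-dimethylnaphthalen-1(4H)-one | CC(=O)c1c(O)cc2c(c1O)C(=O)C=C(O)C2(C)C
A6 | alternative 3 | methyl 6-methyl-6-(6-methyl-4-oxo-4H-pyran-2-yl)-3,5-dioxoheptanoate | COC(=O)CC(=O)CC(=O)C(C)(C)c1cc(=O)cc(C)o1
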